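The flask is slow, and that slowness is what I hand over: when you come back, the starting material should still be the tallest peak. The charges, the earlier runs and the questions stand here.

in all of them: catalyst 10 mol%
- green: starting material 0.034 M; partner 3 equiv; second substrate 0.20 equiv (fed, over 20 min); run made earlier; the fed solution adds 0.20 times the starting volume
- ochre: starting material 0.075 M; partner 3 equiv; second substrate 0.20 equiv (fed, over 20 min); run made earlier; the fed solution adds 0.20 times the starting volume
- red: starting material 0.050 M; partner 3 equiv; second substrate 0.40 equiv (fed, over 20 min); run made earlier; the fed solution adds 0.20 times the starting volume
- flask: starting material 0.050 M; partner 3.00 equiv; second substrate 0.200 equiv (fed, over 20 min); the fed solution adds 0.20 times the starting volume; time 40 min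

- green (time / min: over-reaction product / %, starting material / %, target / %): 4.00: 0, 97, 3; 12.0: 0, 97, 3; 20.0: 4, 93, 1; 30.0: 8, 95, 2
- ochre (time / min: over-reaction product / %, starting material / %, target / %): 4.00: 3, 95, 4; 12.0: 6, 82, 5; 20.0: 12, 78, 9; 30.0: 22, 68, 7
- red (time / min: over-reaction product / %, starting material / %, target / %): 4.00: 1, 98, 1; 12.0: 4, 93, 0; 20.0: 8, 89, 3; 30.0: 12, 84, 4

(scatter of a reading: 1.5 percentage points)

- every charge counts on the volume at the start, and the solution that is fed holds the whole dose
- steps under discussion: target -> over-reaction product; starting material + partner + catalyst <-> catalyst + target; second substrate + partner + catalyst -> catalyst + second product

* the largest share of what was charged as starting material, at 40 min belongs to (over-reaction product / target / starting material)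
* the largest share itself, whichever of these holds it, in percent of the starting material charged

The red run starts at the concentration of the flask and keeps 84% of its starting material at 30.0 min. From that one reading I get 119 min for the time in which starting material halves if it keeps losing the same fraction each minute, the loss half-life. This is a pseudo-first-order reading, with partner in excess and catalyst returned. Red had twice the second substrate of the flask, but even its dose can take just 13.3% of the partner, so I use the figure here. Over 40 min that reading gives an estimate of 79.2% starting material for the flask.

Expect a small target peak: red shows 4% target at 30.0 min, less than its 12% over-reaction product. Don't touch the catalyst or the concentration. The step runs through the catalyst, and with the same equivalents the ochre run at 0.075 M reads 68% at 30.0 min, lower than the 95% of the green run at 0.034 M.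

The forecast says “starting material barely falls in any run” and names starting material at 79%.

The flask gives starting material at 81.3%, with 15.6% over-reaction product and 3.06% target.

    target → over-reaction product (k = 0.00210 s⁻¹)
    starting material + partner + catalyst ⇌ catalyst + target (K = 12.0 L mol⁻¹, k = 0.160 L² mol⁻² s⁻¹)
    second substrate + partner + catalyst → catalyst + second product (k = 0.290 L² mol⁻² s⁻¹)

At 40.0 min the forward step alone gives starting material a half-life of 150 min, long against the 40 min of the flask. The loss in the flask corresponds to a loss half-life of 134 min; my reading from the red run was 119 min. Stretched in proportion to the loading, my reading becomes 199 min for the neighbour flask with 6 mol% of catalyst and gives an estimate of 87.0% starting material; that neighbour flask holds 88.1%.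

The data were generated by integration for an exercise, noise included.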